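**Retrosynthetic overview**

1. The only ring, the 11-membered carbocycle, is opened at the C2–C3 bond of the diene. An acyclic 2-bromo-1-alkene with a vinyl group on the quaternary carbon closes it in the last step by an 11-endo Heck reaction.
2. Key disconnection: the C9–O alkyl–oxygen bond of the ester. Unprotected vanillic acid displaces the activated (R)-carbinol with inversion (Mitsunobu), which joins the two halves and puts the single stereocentre into its final S configuration.
3. The C5–C6 bond comes from a Negishi coupling of an E-alkenyl iodide with (3-bromobut-3-en-1-yl)zinc iodide. The alkenyl iodide comes from carboalumination–iodination of a homopropargylic alcohol.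
4. C8–C9–C10 is (S)-epichlorohydrin, opened at both CH2 termini: by prenylmagnesium chloride through its γ-carbon (C10–C11, giving the quaternary centre and vinyl group) and by lithium acetylide (C7–C8).
5. Ring order: no ring exists until the final step. The route is 7 steps, 6 in the longest line.

Assumption: atom labels C1–C11 and C15 are humulane locants (C9 carries oxygen, C11 is the gem-dimethyl carbon, C3 carries the exocyclic CH2 = C15, C7 is the methyl-bearing alkene carbon), and prenylmagnesium chloride is bought as its THF solution.

**Route**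

Step 1
Reactants: 1 (S)-epichlorohydrin; 2 prenylmagnesium chloride, (CH3)2C=CHCH2MgCl
Product: 4 (2S)-2-(2,2-dimethylbut-3-en-1-yl)oxirane, via chlorohydrin alkoxide 3 (not isolated)
Conditions: 2 (1.2 equiv), THF, −40 → 0 °C, no copper; then 5 M aq NaOH, 0 → 23 °C
Reagents that add atoms: none
Why: Allylic Grignard reagents open terminal epoxides at the CH2 carbon through a cyclic SE2′ transition state in which the γ-carbon of the prenyl unit attacks (copper is left out because it would switch to α-attack), so the C10–C11 bond and the quaternary centre form together; the chlorohydrin alkoxide 3 then closes by intramolecular Williamson displacement, and since no bond to the stereocentre is made or broken, 4 keeps the configuration of 1.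

Step 2
Reactants: 4 (2S)-2-(2,2-dimethylbut-3-en-1-yl)oxirane
Product: 5 (4R)-6,6-dimethyloct-7-en-1-yn-4-ol
Conditions: LiC≡CH·H2NCH2CH2NH2 (2 equiv), DMSO, 0 → 23 °C; H2O quench
Reagents that add atoms: lithium acetylide–ethylenediamine complex, [Li]C#C.NCCN
Why: SN2 opening of a terminal epoxide at its CH2 carbon by lithium acetylide forms C7–C8 without touching the carbinol carbon, whose descriptor changes from S to R only because the ligand priorities change.

Step 3
Reactants: 5 (4R)-6,6-dimethyloct-7-en-1-yn-4-ol
Product: 7 (1E,4S)-1-iodo-2,6,6-trimethylocta-1,7-dien-4-ol, via alkenylalane 6 (not isolated)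
Conditions: AlMe3 (3 equiv), Cp2ZrCl2 (0.3 equiv), CH2Cl2, 0 → 23 °C; then I2 (1.5 equiv), THF, −30 → 0 °C
Reagents that add atoms: trimethylaluminium, C[Al](C)C; iodine, II
Why: Negishi zirconium-catalysed carboalumination adds methyl and aluminium syn across the terminal alkyne with aluminium on the terminal carbon, and iodinolysis of 6 proceeds with retention, which fixes the E trisubstituted C6=C7 alkene; the vinyl group on the quaternary carbon is too hindered to be carbometallated, and the descriptor changes from R to S by priority only.

Step 4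
Reactants: 8 3-bromobut-3-en-1-ol
Product: 9 2-bromo-4-iodobut-1-ene
Conditions: I2, PPh3, imidazole, CH2Cl2, 0 → 23 °C
Reagents that add atoms: iodine, II
Why: Appel-type iodination, in which iodide displaces the primary alkoxyphosphonium ion in an SN2 step while the alkenyl bromide is inert.

Step 5
Reactants: 7 (1E,4S)-1-iodo-2,6,6-trimethylocta-1,7-dien-4-ol; 9 2-bromo-4-iodobut-1-ene
Product: 11 (5R,7E)-11-bromo-3,3,7-trimethyldodeca-1,7,11-trien-5-ol, via organozinc iodide 10 (not isolated)
Conditions: 9, Zn dust (BrCH2CH2Br, Me3SiCl activation), THF, 35 °C; then 7 (0.4 equiv relative to 9), Pd(PPh3)4 (5 mol%), THF, 23 °C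
Reagents that add atoms: none
Why: Zinc inserts into the primary carbon–iodine bond of 9 and leaves the alkenyl bromide alone, and Negishi alkenyl–alkyl cross-coupling then joins C5 to C6 with retention of the E geometry, because zerovalent palladium adds to the alkenyl iodide of 7 much faster than to the 1,1-disubstituted alkenyl bromide at 23 °C; the excess of 10 covers slow protonolysis by the free hydroxyl group.

Step 6 (key C–O bond)
Reactants: 11 (5R,7E)-11-bromo-3,3,7-trimethyldodeca-1,7,11-trien-5-ol; 12 vanillic acid
Product: 13 (5S,7E)-11-bromo-3,3,7-trimethyldodeca-1,7,11-trien-5-yl 4-hydroxy-3-methoxybenzoate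
Conditions: 12 (1.5 equiv), PPh3, DIAD (1.6 equiv each), THF, 0 → 23 °C
Reagents that add atoms: none
Why: Mitsunobu esterification, in which the alcohol is activated as its alkoxyphosphonium ion and displaced in an SN2 step by the vanillate carboxylate, forming the C9–O bond with inversion (5R to 5S, the configuration of the target); the carboxylic acid (pKa about 4.5) is alkylated in preference to the phenol (pKa about 9), so no protecting group is needed.

Step 7
Reactants: 13 (5S,7E)-11-bromo-3,3,7-trimethyldodeca-1,7,11-trien-5-yl 4-hydroxy-3-methoxybenzoate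
Product: 14 (1S,3E,8E)-3,10,10-trimethyl-7-methylidenecycloundeca-3,8-dien-1-yl 4-hydroxy-3-methoxybenzoate
Conditions: Pd(OAc)2 (10 mol%), P(o-tol)3 (25 mol%), n-Bu4NBr (1 equiv), NaHCO3 (3 equiv), DMF, 85 °C, 13 added by syringe pump over 12 h to 2 mM
Reagents that add atoms: none
Why: Proposed new method: an 11-endo Mizoroki–Heck macrocyclisation of a 2-bromo-1-alkene onto a neopentyl-type vinyl group; zerovalent palladium (formed from Pd(OAc)2 and the phosphine) inserts into the carbon–bromine bond, the alkenylpalladium bromide adds across the vinyl group with carbon going to the unsubstituted terminus C2 (the quaternary C11 blocks the internal carbon and the halide-rich neutral pathway favours terminal attack), and the resulting alkylpalladium at C1 has β-hydrogen only on C2 because C11 is quaternary, so syn β-hydride elimination can only give the conjugated E diene without chain walking; the trisubstituted alkene cannot compete because it could only close 4-exo or 5-endo, the gem-dimethyl group helps to fold the chain and the free phenol and ester are tolerated; the closest known reaction types are the intermolecular Heck coupling of 2-bromo-1-alkenes with 3,3-dimethylbut-1-ene to E 2-substituted 1,3-dienes and endo-selective Heck macrocyclisations to rings of 13 or more atoms, and an all-carbon 11-membered ring closed in this way is, as far as is known, without precedent.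

**Compound list**

1 | (S)-epichlorohydrin, (2S)-2-(chloromethyl)oxirane | ClC[C@@H]1CO1 | starting material
2 | prenylmagnesium chloride, (3-methylbut-2-en-1-yl)magnesium chloride | CC(C)=CC[Mg]Cl | starting material
3 | chloromagnesium (2S)-1-chloro-4,4-dimethylhex-5-en-2-olate (chlorohydrin alkoxide, not isolated) | C=CC(C)(C)C[C@H](O[Mg]Cl)CCl | intermediate
4 | (2S)-2-(2,2-dimethylbut-3-en-1-yl)oxirane | C=CC(C)(C)C[C@H]1CO1 | intermediate
5 | (4R)-6,6-dimethyloct-7-en-1-yn-4-ol | C=CC(C)(C)C[C@H](O)CC#C | intermediate
6 | [(1E,4S)-4-(dimethylalumanyloxy)-2,6,6-trimethylocta-1,7-dien-1-yl]dimethylalane (alkenylalane, not isolated) | C=CC(C)(C)C[C@H](O[Al](C)C)C/C(C)=C/[Al](C)C | intermediate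
7 | (1E,4S)-1-iodo-2,6,6-trimethylocta-1,7-dien-4-ol | C=CC(C)(C)C[C@H](O)C/C(C)=C/I | intermediate
8 | 3-bromobut-3-en-1-ol | C=C(Br)CCO | starting material
9 | 2-bromo-4-iodobut-1-ene | C=C(Br)CCI | intermediate
10 | (3-bromobut-3-en-1-yl)zinc iodide (not isolated) | C=C(Br)CC[Zn]I | intermediate
11 | (5R,7E)-11-bromo-3,3,7-trimethyldodeca-1,7,11-trien-5-ol | C=CC(C)(C)C[C@H](O)C/C(C)=C/CCC(Br)=C | intermediate
12 | vanillic acid, 4-hydroxy-3-methoxybenzoic acid | COc1cc(C(=O)O)ccc1O | starting material
13 | (5S,7E)-11-bromo-3,3,7-trimethyldodeca-1,7,11-trien-5-yl 4-hydroxy-3-methoxybenzoate | C=CC(C)(C)C[C@@H](OC(=O)c1ccc(O)c(OC)c1)C/C(C)=C/CCC(Br)=C | intermediate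
14 | (1S,3E,8E)-3,10,10-trimethyl-7-methylidenecycloundeca-3,8-dien-1-yl 4-hydroxy-3-methoxybenzoate | C=C1/C=C/C(C)(C)C[C@@H](OC(=O)c2ccc(O)c(OC)c2)C/C(C)=C/CC1 | target

**Step count and risks**

Total steps: 7. Longest linear sequence: 6 (steps 1, 2, 3, 5, 6, 7 from (S)-epichlorohydrin); step 4 is a one-step side branch.

The three steps most likely to fail:

Step 7 (the new 11-endo Heck closure). The risks are oligomerisation, migration of the new diene by palladium hydride, or poor turnover at 2 mM. The fallback uses known chemistry, sets out from 13 and comes back at 14. Stille coupling of the alkenyl bromide with tributyl(vinyl)stannane (Pd(PPh3)4, toluene, 90 °C) gives the 2-substituted butadiene (5S,7E)-3,3,7-trimethyl-11-methylidenetrideca-1,7,12-trien-5-yl 4-hydroxy-3-methoxybenzoate F1. Diene–ene ring-closing metathesis between its two monosubstituted vinyl groups (second-generation Hoveyda–Grubbs catalyst, (SIMes)RuCl2(=CH–C6H4-2-O-i-Pr), 10 mol%, toluene, 80 °C, 1 mM, argon sparge) then forms the C1=C2 bond, releases ethene and gives 14.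

Step 5 (Negishi coupling). The risk is that the alkenyl bromide carried by the zinc reagent and by the product also enters the palladium cycle, together with loss of reagent to the free hydroxyl group. The fallback masks the bromoalkene as a silyl alkyne, sets out from 7 and comes back at 11. Negishi coupling of 7 (Pd(PPh3)4, THF, 23 °C) with [4-(trimethylsilyl)but-3-yn-1-yl]zinc iodide F2, made in the flask from purchased (4-iodobut-1-yn-1-yl)trimethylsilane and zinc dust, gives (5R,7E)-3,3,7-trimethyl-12-(trimethylsilyl)dodeca-1,7-dien-11-yn-5-ol F3. K2CO3 in MeOH removes the silyl group to give (5R,7E)-3,3,7-trimethyldodeca-1,7-dien-11-yn-5-ol F4. Nickel-catalysed α-selective hydroalumination (NiCl2(dppp) 3 mol%, i-Bu2AlH 2.3 equiv, THF, 23 °C) gives the diisobutylaluminium alkoxide of (5R,7E)-11-(diisobutylalumanyl)-3,3,7-trimethyldodeca-1,7,11-trien-5-ol F5 (not isolated), and N-bromosuccinimide at 0 °C turns its carbon–aluminium bond into the carbon–bromine bond of 11.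

Step 1 (reverse prenylation of epichlorohydrin). The risks are partial α-attack of the prenyl reagent, chloride-mediated erosion of the enantiomeric purity, and loss of the volatile epoxide. The fallback replaces the allylic nucleophile by a tertiary carbanion of unambiguous regiochemistry, sets out from 1 and comes back at 4. Lithiated isobutyronitrile (LiN(i-Pr)2, THF, −78 °C) opens 1 at the epoxide CH2 to give lithium (4S)-5-chloro-4-hydroxy-2,2-dimethylpentanenitrile alkoxide F6 (not isolated), which closes on warming to 2,2-dimethyl-3-[(2S)-oxiran-2-yl]propanenitrile F7. Reduction with i-Bu2AlH (1.1 equiv, toluene, −78 °C, aqueous potassium sodium tartrate work-up) gives 2,2-dimethyl-3-[(2S)-oxiran-2-yl]propanal F8, and Wittig methylenation (Ph3P=CH2, THF, 0 °C) returns to 4.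

**Further compounds**

F1 | step 7 | (5S,7E)-3,3,7-trimethyl-11-methylidenetrideca-1,7,12-trien-5-yl 4-hydroxy-3-methoxybenzoate | C=CC(C)(C)C[C@@H](OC(=O)c1ccc(O)c(OC)c1)C/C(C)=C/CCC(=C)C=C
F2 | step 5 | [4-(trimethylsilyl)but-3-yn-1-yl]zinc iodide | C[Si](C)(C)C#CCC[Zn]I
F3 | step 5 | (5R,7E)-3,3,7-trimethyl-12-(trimethylsilyl)dodeca-1,7-dien-11-yn-5-ol | C=CC(C)(C)C[C@H](O)C/C(C)=C/CCC#C[Si](C)(C)C
F4 | step 5 | (5R,7E)-3,3,7-trimethyldodeca-1,7-dien-11-yn-5-ol | C=CC(C)(C)C[C@H](O)C/C(C)=C/CCC#C
F5 | step 5 | diisobutylaluminium alkoxide of (5R,7E)-11-(diisobutylalumanyl)-3,3,7-trimethyldodeca-1,7,11-trien-5-ol | C=CC(C)(C)C[C@H](O[Al](CC(C)C)CC(C)C)C/C(C)=C/CCC(=C)[Al](CC(C)C)CC(C)C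
F6 | step 1 | lithium (4S)-5-chloro-4-hydroxy-2,2-dimethylpentanenitrile alkoxide | N#CC(C)(C)C[C@H](O[Li])CCl
F7 | step 1 | 2,2-dimethyl-3-[(2S)-oxiran-2-yl]propanenitrile | N#CC(C)(C)C[C@H]1CO1
F8 | step 1 | 2,2-dimethyl-3-[(2S)-oxiran-2-yl]propanal | O=CC(C)(C)C[C@H]1CO1
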